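The cyclopentane is closed last, on a finished cycloheptene: the bond from the ring methylene C3 to the isopropyl-bearing carbon C4 is made by a 5-exo-trig alkyl radical cyclisation. The precursor is a cycloheptenol whose quaternary carbon C1 carries a 2-(phenylselanyl)ethyl arm and whose carbinol carbon C5 carries a 2-methylprop-1-enyl group on the same face. In one operation the step closes the five-membered ring, creates stereocentre C4 and converts the alkene terminus into the isopropyl group. It exploits the vicinal pair of fully substituted ring-fusion carbons C1 and C5 shared by the five- and seven-membered rings, which holds radical and alkene together and lets allylic strain direct isopropyl cis to the hydroxyl.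

Key step: step 9

Remark on numbering: C1–C10 are the daucane skeleton atoms (C1 methyl-bearing ring-fusion carbon; C2, C3 cyclopentane CH2; C4 isopropyl-bearing CH; C5 carbinol ring-fusion carbon; C6, C7 CH2; C8=C9 alkene with methyl on C8; C10 acyloxy-bearing CH). In this numbering the target is (1R,4R,5S,10S), with methyl, hydroxyl, isopropyl and ester oxygen all on one face of the cis-fused bicycle.

Assumption: ethyl (3R)-3-hydroxypent-4-enoate is bought as the single enantiomer; failing that, it is reached from the racemic aldol of ethyl acetate and acrolein by lipase resolution.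

Step 1
Reactants: 1 ethyl (3R)-3-hydroxypent-4-enoate; 2 prenyl bromide (1-bromo-3-methylbut-2-ene)
Product: 4 ethyl (2S,3S)-3-hydroxy-2-(3-methylbut-2-en-1-yl)pent-4-enoate, via dilithium dianion 3 (not isolated)
Conditions: LiN(iPr)2 (2.2 equiv), THF, −78 → −20 °C; then 2, DMPU, −78 → 0 °C
Reagents that add atoms: prenyl bromide (2), CC(C)=CCBr
Why: Fráter–Seebach alkylation: the lithium-chelated dianion 3 is attacked at C2 by the allylic bromide on the face anti to the vinyl substituent of the carbinol carbon, which should give the anti (2S,3S) ester, the C2 configuration being provisional because this centre is enolised again in step 2.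

Step 2
Reactants: 4 ethyl (2S,3S)-3-hydroxy-2-(3-methylbut-2-en-1-yl)pent-4-enoate
Product: 6 ethyl (2R,3S)-3-hydroxy-2-methyl-2-(3-methylbut-2-en-1-yl)pent-4-enoate, via dilithium dianion 5 (not isolated)
Conditions: LiN(iPr)2 (2.5 equiv), THF, −78 → −10 °C; then MeI, DMPU, −78 → 0 °C
Reagents that add atoms: iodomethane, CI
Why: Second Fráter–Seebach alkylation: the chelated tetrasubstituted dianion 5 again takes the electrophile anti to the vinyl group, so that the small and reactive iodomethane enters where prenyl stood and the quaternary centre C1 should form as (2R), the C1/C10 relation of the target.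

Step 3
Reactants: 6 ethyl (2R,3S)-3-hydroxy-2-methyl-2-(3-methylbut-2-en-1-yl)pent-4-enoate
Product: 7 ethyl (2R,3S)-3-[(tert-butyldimethylsilyl)oxy]-2-methyl-2-(3-methylbut-2-en-1-yl)pent-4-enoate
Conditions: TBSOTf, 2,6-lutidine, CH2Cl2, 0 °C
Reagents that add atoms: tert-butyldimethylsilyl trifluoromethanesulfonate, CC(C)(C)[Si](C)(C)OS(=O)(=O)C(F)(F)F
Why: Silyl ether formation with the silyl triflate and a hindered pyridine base, reactive enough for a secondary alcohol next to a quaternary carbon; no stereocentre is touched and the bulky silyloxy group later shields one ring face.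

Step 4
Reactants: 7 ethyl (2R,3S)-3-[(tert-butyldimethylsilyl)oxy]-2-methyl-2-(3-methylbut-2-en-1-yl)pent-4-enoate
Product: 10 (3R)-3-[(1S)-1-[(tert-butyldimethylsilyl)oxy]prop-2-en-1-yl]-3-methyloxolan-2-one, via ozonide 8 (not isolated), via hydroxy ester 9 (not isolated)
Conditions: O3 (1 equiv, Sudan Red 7B end-point), CH2Cl2, −78 °C; NaBH4, EtOH, −78 → 0 °C; PPTS (cat.), PhH, 50 °C
Reagents that add atoms: ozone, [O-][O+]=O
Why: Chemoselective ozonolysis with reductive work-up followed by lactonisation: the electron-rich trisubstituted prenyl alkene is cleaved far faster than the vinyl group (monosubstituted, deactivated by the allylic silyloxy group and shielded by the quaternary carbon), NaBH4 reduces ozonide 8 to primary alcohol 9 and mild acid closes the five-membered lactone, no stereocentre being touched.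

Step 5
Reactants: 10 (3R)-3-[(1S)-1-[(tert-butyldimethylsilyl)oxy]prop-2-en-1-yl]-3-methyloxolan-2-one; 11 homoallylic bromide 4-bromo-2-methylbut-1-ene
Product: 14 (6R,7S)-7-[(tert-butyldimethylsilyl)oxy]-6-(2-hydroxyethyl)-2,6-dimethylnona-1,8-dien-5-one, via (3-methylbut-3-en-1-yl)lithium 12 (not isolated), via lithium lactolate 13 (not isolated)
Conditions: 11, Li (2.2 equiv), Et2O, 0 °C; then 10, THF, −78 °C; H2O quench at −78 °C
Reagents that add atoms: 4-bromo-2-methylbut-1-ene (11), C=C(C)CCBr, used as its lithium derivative 12, [Li]CCC(C)=C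
Why: Addition of an organolithium reagent to a lactone: the tetrahedral lithium lactolate 13 should persist at −78 °C until the quench so that the ketone is released only in the absence of reagent, which secures mono-addition, and the quaternary alpha-carbon rules out enolisation.

Step 6
Reactants: 14 (6R,7S)-7-[(tert-butyldimethylsilyl)oxy]-6-(2-hydroxyethyl)-2,6-dimethylnona-1,8-dien-5-one
Product: 15 (2R,3S)-3-[(tert-butyldimethylsilyl)oxy]-2-(2-hydroxyethyl)-2,5-dimethylcyclohept-4-en-1-one
Conditions: second-generation Grubbs catalyst (5 mol%), CH2Cl2 (0.005 M), 40 °C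
Reagents that add atoms: none
Why: Ring-closing olefin metathesis between the 1,1-disubstituted and the monosubstituted alkene should give the trisubstituted cycloheptene (C8=C9), helped by the gem-disubstituted C1 in the tether and driven by loss of ethene; free hydroxyl, ketone and silyl ether are tolerated and no stereocentre is formed.

Step 7
Reactants: 15 (2R,3S)-3-[(tert-butyldimethylsilyl)oxy]-2-(2-hydroxyethyl)-2,5-dimethylcyclohept-4-en-1-one
Product: 16 (2R,3S)-3-[(tert-butyldimethylsilyl)oxy]-2,5-dimethyl-2-[2-(phenylselanyl)ethyl]cyclohept-4-en-1-one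
Conditions: N-(phenylselanyl)phthalimide, Bu3P, THF, 0 °C → rt
Reagents that add atoms: N-(phenylselanyl)phthalimide, O=C1c2ccccc2C(=O)N1[Se]c1ccccc1
Why: Mitsunobu-type substitution: Bu3P and the selenoimide convert the primary alcohol into an alkoxyphosphonium salt that phenylselenide displaces by SN2 at C3 under neutral conditions, leaving ketone, silyl ether and ring alkene untouched.

Step 8
Reactants: 16 (2R,3S)-3-[(tert-butyldimethylsilyl)oxy]-2,5-dimethyl-2-[2-(phenylselanyl)ethyl]cyclohept-4-en-1-one; 17 (2-methylprop-1-en-1-yl)magnesium bromide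
Product: 18 (1S,2R,3S)-3-[(tert-butyldimethylsilyl)oxy]-2,5-dimethyl-1-(2-methylprop-1-en-1-yl)-2-[2-(phenylselanyl)ethyl]cyclohept-4-en-1-ol
Conditions: 17 (3 equiv), LaCl3·2LiCl (0.3 equiv), THF, −20 → 0 °C
Reagents that add atoms: (2-methylprop-1-en-1-yl)magnesium bromide (17), CC(C)=C[Mg]Br
Why: Grignard 1,2-addition promoted by LaCl3·2LiCl, which favours addition over enolisation of the hindered ketone; attack should come along the axial-type trajectory anti to the pseudo-axial C1 methyl group and on the face free of the C10 silyloxy group, that is syn to the selenoethyl arm, which sets C5 with its hydroxyl cis to the C1 methyl and the C10 oxygen (1S in the name of 18).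

Step 9
Reactants: 18 (1S,2R,3S)-3-[(tert-butyldimethylsilyl)oxy]-2,5-dimethyl-1-(2-methylprop-1-en-1-yl)-2-[2-(phenylselanyl)ethyl]cyclohept-4-en-1-ol
Product: 21 (3R,3aS,8S,8aR)-8-[(tert-butyldimethylsilyl)oxy]-6,8a-dimethyl-3-(propan-2-yl)-1,2,3,3a,4,5,8,8a-octahydroazulen-3a-ol, via primary alkyl radical 19 (not isolated), via tertiary radical 20 (not isolated)
Conditions: Bu3SnH (1.5 equiv, syringe pump), AIBN (0.2 equiv), PhH (0.01 M), 80 °C
Reagents that add atoms: none
Why: Bu3Sn• removes the phenylselanyl group to give the primary C3 radical 19, which adds to the near carbon C4 of the 2-methylprop-1-enyl group, and the tertiary radical 20 so formed takes a hydrogen atom from Bu3SnH to carry the chain; the closest known reaction type is the tin hydride 5-hexenyl radical cyclisation of an alkyl selenide or halide onto a dimethyl-substituted alkene terminus. The cyclopentane closes in the 5-exo-trig mode and the former alkene terminus becomes the isopropyl group. The cis ring fusion is already in place before the closure because arm and alkenyl group sit on the same face at C1 and C5, and the new stereocentre C4 is controlled by the chair-like transition state in which the C5–C6 ring bond is pseudo-equatorial and the small C5 hydroxyl lies inside, eclipsing the alkene, so that allylic 1,3-strain with the cis-methyl group is minimal and isopropyl ends cis to the hydroxyl and the C1 methyl on the convex face. The step needs 5-exo closure onto C4 to beat direct reduction of 19, 6-endo attack on the dimethyl-substituted carbon and the bridging 5-exo attack on C9 of the ring alkene. High dilution with slow addition of the stannane, the gem-dialkyl effect of the two fully substituted carbons in the tether and the strain of the bridged bicyclo[4.2.1]nonane alternative should secure this.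

Step 10
Reactants: 21 (3R,3aS,8S,8aR)-8-[(tert-butyldimethylsilyl)oxy]-6,8a-dimethyl-3-(propan-2-yl)-1,2,3,3a,4,5,8,8a-octahydroazulen-3a-ol
Product: 22 (3R,3aS,8S,8aR)-6,8a-dimethyl-3-(propan-2-yl)-1,2,3,3a,4,5,8,8a-octahydroazulene-3a,8-diol
Conditions: Bu4NF, THF, 50 °C
Reagents that add atoms: none
Why: Fluoride-induced cleavage of the silyl ether (desilylation), driven by the strong Si–F bond; gentle warming is needed for the hindered secondary ether and the tertiary alcohol and alkene are inert.

Step 11
Reactants: 22 (3R,3aS,8S,8aR)-6,8a-dimethyl-3-(propan-2-yl)-1,2,3,3a,4,5,8,8a-octahydroazulene-3a,8-diol; 23 4-methoxybenzoyl chloride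
Product: 24 (1R,3aR,4S,8aS)-8a-hydroxy-3a,6-dimethyl-1-(propan-2-yl)-1,2,3,3a,4,7,8,8a-octahydroazulen-4-yl 4-methoxybenzoate (target)
Conditions: 23, Et3N, DMAP (cat.), CH2Cl2, rt
Reagents that add atoms: 4-methoxybenzoyl chloride (23), COc1ccc(cc1)C(Cl)=O
Why: DMAP-catalysed acylation (nucleophilic catalysis via the acylpyridinium ion) of the secondary allylic alcohol; the tertiary ring-fusion hydroxyl is too hindered to react, so the mono-ester with all four stereocentres unchanged, the target, should result.

Compound list
1 | ethyl (3R)-3-hydroxypent-4-enoate | O[C@H](CC(=O)OCC)C=C | starting material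
2 | prenyl bromide (1-bromo-3-methylbut-2-ene) | CC(C)=CCBr | starting material
3 | dilithium dianion of 1 (lithium alkoxide and lithium ester enolate) | [Li]O[C@@H](C=C)C=C(O[Li])OCC | intermediate
4 | ethyl (2S,3S)-3-hydroxy-2-(3-methylbut-2-en-1-yl)pent-4-enoate | O[C@@H](C=C)[C@H](CC=C(C)C)C(=O)OCC | intermediate
5 | dilithium dianion of 4 | [Li]O[C@@H](C=C)C(CC=C(C)C)=C(O[Li])OCC | intermediate
6 | ethyl (2R,3S)-3-hydroxy-2-methyl-2-(3-methylbut-2-en-1-yl)pent-4-enoate | O[C@@H](C=C)[C@@](C)(CC=C(C)C)C(=O)OCC | intermediate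
7 | ethyl (2R,3S)-3-[(tert-butyldimethylsilyl)oxy]-2-methyl-2-(3-methylbut-2-en-1-yl)pent-4-enoate | CC(C)(C)[Si](C)(C)O[C@@H](C=C)[C@@](C)(CC=C(C)C)C(=O)OCC | intermediate
8 | ozonide: ethyl (2R,3S)-3-[(tert-butyldimethylsilyl)oxy]-2-[(5,5-dimethyl-1,2,4-trioxolan-3-yl)methyl]-2-methylpent-4-enoate | CC(C)(C)[Si](C)(C)O[C@@H](C=C)[C@@](C)(CC1OOC(C)(C)O1)C(=O)OCC | intermediate
9 | hydroxy ester: ethyl (2R,3S)-3-[(tert-butyldimethylsilyl)oxy]-2-(2-hydroxyethyl)-2-methylpent-4-enoate | CC(C)(C)[Si](C)(C)O[C@@H](C=C)[C@@](C)(CCO)C(=O)OCC | intermediate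
10 | (3R)-3-[(1S)-1-[(tert-butyldimethylsilyl)oxy]prop-2-en-1-yl]-3-methyloxolan-2-one | O=C1OCC[C@]1(C)[C@H](C=C)O[Si](C)(C)C(C)(C)C | intermediate
11 | 4-bromo-2-methylbut-1-ene | C=C(C)CCBr | starting material
12 | (3-methylbut-3-en-1-yl)lithium | [Li]CCC(C)=C | intermediate
13 | lithium lactolate: lithium salt of the 2-hydroxy-2-(3-methylbut-3-en-1-yl)oxolane formed from 10 (either epimer at the new carbon) | [Li]OC1(CCC(C)=C)OCC[C@]1(C)[C@H](C=C)O[Si](C)(C)C(C)(C)C | intermediate
14 | (6R,7S)-7-[(tert-butyldimethylsilyl)oxy]-6-(2-hydroxyethyl)-2,6-dimethylnona-1,8-dien-5-one | C=C(C)CCC(=O)[C@](C)(CCO)[C@H](C=C)O[Si](C)(C)C(C)(C)C | intermediate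
15 | (2R,3S)-3-[(tert-butyldimethylsilyl)oxy]-2-(2-hydroxyethyl)-2,5-dimethylcyclohept-4-en-1-one | O=C1CCC(C)=C[C@H](O[Si](C)(C)C(C)(C)C)[C@@]1(C)CCO | intermediate
16 | (2R,3S)-3-[(tert-butyldimethylsilyl)oxy]-2,5-dimethyl-2-[2-(phenylselanyl)ethyl]cyclohept-4-en-1-one | O=C1CCC(C)=C[C@H](O[Si](C)(C)C(C)(C)C)[C@@]1(C)CC[Se]c1ccccc1 | intermediate
17 | (2-methylprop-1-en-1-yl)magnesium bromide | CC(C)=C[Mg]Br | starting material
18 | (1S,2R,3S)-3-[(tert-butyldimethylsilyl)oxy]-2,5-dimethyl-1-(2-methylprop-1-en-1-yl)-2-[2-(phenylselanyl)ethyl]cyclohept-4-en-1-ol | CC(C)(C)[Si](C)(C)O[C@H]1C=C(C)CC[C@](O)(C=C(C)C)[C@]1(C)CC[Se]c1ccccc1 | intermediate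
19 | primary alkyl radical (18 with the phenylselanyl group replaced by a radical centre at C3) | CC(C)(C)[Si](C)(C)O[C@H]1C=C(C)CC[C@](O)(C=C(C)C)[C@]1(C)C[CH2] | intermediate
20 | tertiary radical (cyclised skeleton of 21 with the radical centre on the future isopropyl carbon) | CC(C)(C)[Si](C)(C)O[C@H]2C=C(C)CC[C@]3(O)[C@@H]([C](C)C)CC[C@]23C | intermediate
21 | (3R,3aS,8S,8aR)-8-[(tert-butyldimethylsilyl)oxy]-6,8a-dimethyl-3-(propan-2-yl)-1,2,3,3a,4,5,8,8a-octahydroazulen-3a-ol | CC(C)(C)[Si](C)(C)O[C@H]2C=C(C)CC[C@]3(O)[C@@H](C(C)C)CC[C@]23C | intermediate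
22 | (3R,3aS,8S,8aR)-6,8a-dimethyl-3-(propan-2-yl)-1,2,3,3a,4,5,8,8a-octahydroazulene-3a,8-diol | O[C@H]2C=C(C)CC[C@]3(O)[C@@H](C(C)C)CC[C@]23C | intermediate
23 | 4-methoxybenzoyl chloride | COc1ccc(cc1)C(Cl)=O | starting material
24 | (1R,3aR,4S,8aS)-8a-hydroxy-3a,6-dimethyl-1-(propan-2-yl)-1,2,3,3a,4,7,8,8a-octahydroazulen-4-yl 4-methoxybenzoate | COc1ccc(C(=O)O[C@H]2C=C(C)CC[C@]3(O)[C@@H](C(C)C)CC[C@]23C)cc1 | target

Total step count: 11. Longest linear sequence: 11 steps (from 1; the route is fully linear).

Steps most likely to fail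

Step 8. What may go wrong: poor facial selectivity of the alkenyl addition (attack from the methyl-bearing face), or enolisation of the hindered ketone instead of addition. Fallback: the alkenyl group is built in two stages from a slimmer nucleophile. Starting from 16, prop-1-ynylmagnesium bromide (THF, LaCl3·2LiCl, 0 °C) adds to the ketone; the rod-like alkynyl nucleophile should follow the axial-type trajectory more strictly than the branched alkenyl reagent and give the propargylic alcohol F1. Alkoxide-directed carbomagnesiation of F1 with MeMgBr and catalytic Fe(acac)3 in THF then places methyl on the distal alkyne carbon and magnesium on the proximal one. Protonation on work-up gives the 2-methylprop-1-enyl carbinol 18, where the route is rejoined; no alkene geometry arises because the terminus carries two methyl groups.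

Step 9. What may go wrong: reduction of the primary radical before it closes, addition to C9 of the ring alkene, or erosion of the facial control at C4. Fallback: a closed-shell closure of the same C3–C4 bond by an intramolecular carbonyl-ene reaction. Starting from 15, addition of 17 (3 equiv, LaCl3·2LiCl, as in step 8) should give the diol F2, and TEMPO/PhI(OAc)2 oxidises only its primary alcohol to the aldehyde F3. Me2AlCl (CH2Cl2, −78 °C; the first equivalent caps the tertiary hydroxyl as its aluminium alkoxide) promotes the ene reaction of the C3 aldehyde with the trisubstituted alkene through the same chair-like arrangement, giving the isopropenyl cyclopentanol F4. H2 with RhCl(PPh3)3 reduces only the 1,1-disubstituted alkene to the isopropyl cyclopentanol F5. The secondary C3 hydroxyl is converted with 1,1'-thiocarbonyldiimidazole into the imidazolide F6, and Barton–McCombie deoxygenation (Bu3SnH, AIBN, toluene, 110 °C) gives 21, where the route is rejoined.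

Step 5. What may go wrong: double addition of the organolithium reagent after premature collapse of the lactolate, or no addition to the hindered carbonyl. Fallback: the lactone is opened at its other end first. Starting from 10, PhSeNa (from (PhSe)2 and NaBH4, DMF, 110 °C) opens the lactone by SN2 attack at the O–CH2 carbon (C3) to give the seleno acid F7. Activation ((COCl)2, cat. DMF; then MeNHOMe·HCl, pyridine) gives the N-methoxy-N-methylamide F8. The Grignard reagent made from 11 and Mg (THF, 0 °C → rt) adds once through its stable magnesium chelate to give the keto diene F9. Ring-closing metathesis (second-generation Grubbs catalyst, CH2Cl2, 40 °C) then gives 16, so that 14, 15 and step 7 are bypassed.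

Further compounds
F1 | step 8 | propargylic alcohol: 3-[(tert-butyldimethylsilyl)oxy]-2,5-dimethyl-2-[2-(phenylselanyl)ethyl]-1-(prop-1-yn-1-yl)cyclohept-4-en-1-ol, configured as 18 | CC(C)(C)[Si](C)(C)O[C@H]1C=C(C)CC[C@](O)(C#CC)[C@]1(C)CC[Se]c1ccccc1
F2 | step 9 | diol: (1S,2R,3S)-3-[(tert-butyldimethylsilyl)oxy]-2-(2-hydroxyethyl)-2,5-dimethyl-1-(2-methylprop-1-en-1-yl)cyclohept-4-en-1-ol | CC(C)(C)[Si](C)(C)O[C@H]1C=C(C)CC[C@](O)(C=C(C)C)[C@]1(C)CCO
F3 | step 9 | aldehyde: F2 with the primary alcohol oxidised to CHO | CC(C)(C)[Si](C)(C)O[C@H]1C=C(C)CC[C@](O)(C=C(C)C)[C@]1(C)CC=O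
F4 | step 9 | isopropenyl cyclopentanol: 21 with prop-1-en-2-yl in place of isopropyl and an extra hydroxyl on C3 (either epimer) | CC(C)(C)[Si](C)(C)O[C@H]2C=C(C)CC[C@]3(O)[C@@H](C(C)=C)C(O)C[C@]23C
F5 | step 9 | isopropyl cyclopentanol: 21 with an extra hydroxyl on C3 (either epimer) | CC(C)(C)[Si](C)(C)O[C@H]2C=C(C)CC[C@]3(O)[C@@H](C(C)C)C(O)C[C@]23C
F6 | step 9 | imidazolide: O-(imidazol-1-ylthiocarbonyl) derivative of the C3 hydroxyl of F5 | CC(C)(C)[Si](C)(C)O[C@H]2C=C(C)CC[C@]3(O)[C@@H](C(C)C)C(OC(=S)n4ccnc4)C[C@]23C
F7 | step 5 | seleno acid: (2R,3S)-3-[(tert-butyldimethylsilyl)oxy]-2-methyl-2-[2-(phenylselanyl)ethyl]pent-4-enoic acid | CC(C)(C)[Si](C)(C)O[C@@H](C=C)[C@@](C)(CC[Se]c1ccccc1)C(=O)O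
F8 | step 5 | N-methoxy-N-methylamide of F7 | CC(C)(C)[Si](C)(C)O[C@@H](C=C)[C@@](C)(CC[Se]c1ccccc1)C(=O)N(C)OC
F9 | step 5 | keto diene: (6R,7S)-7-[(tert-butyldimethylsilyl)oxy]-2,6-dimethyl-6-[2-(phenylselanyl)ethyl]nona-1,8-dien-5-one | C=C(C)CCC(=O)[C@](C)(CC[Se]c1ccccc1)[C@H](C=C)O[Si](C)(C)C(C)(C)C
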